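| flask | solid substrate | enzyme | remark | time |
|---|---|---|---|---|
| zeta | 0.13 M | 10 µM | run made earlier |  |
| delta | 0.53 M | 10 µM | run made earlier |  |
| Tuesday's | 0.10 M | 10 µM |  | 80 min |
| Sunday's | 0.20 M | 10 µM |  | 80 min |
| Wednesday's | 0.40 M | 10 µM |  | 80 min |

| run | time / min | target / % | solid substrate / % |
|---|---|---|---|
| zeta | 12.0 | 1.1 | 88.0 |
| zeta | 25.0 | 2.0 | 78.6 |
| zeta | 40.0 | 5.9 | 72.1 |
| zeta | 50.0 | 7.4 | 66.7 |
| zeta | 60.0 | 10.1 | 62.8 |
| zeta | 80.0 | 14.2 | 55.3 |
| delta | 6.00 | 0.3 | 98.2 |
| delta | 10.0 | 0 | 97.3 |
| delta | 20.0 | 0 | 95.6 |
| delta | 30.0 | 0.8 | 93.8 |
| delta | 50.0 | 1.8 | 92.3 |
| delta | 80.0 | 3.8 | 88.7 |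

(readings scatter by 0.5 percentage points)

1. [target] (only what is free in solution) at the end for Tuesday's, Sunday's, Wednesday's, in this order
2. the shape of the row from first to last (falls all the way / hardly changes / rises all the way / rises, then falls / falls, then rises)

- solid substrate is a solid; its amount is given per volume of the solution
- the analysis behind the earlier runs scatters by 0.5 percentage points, standard deviation
- at the start none of the solid substrate is in solution
- a reading or a percentage of target counts all its forms, free or not
- the concentration of target that is asked is that of its free form alone
- "hardly changes" means that all values lie within two and a half points (for a concentration: within two and a half percent of the largest)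

Start late in a run, from what is gone at 80.0 min. Zeta keeps 55.3% of its charge, which means 0.0581 M has left it; this bite, the amount of solid gone per volume by that time, is what I carry. A fraction lost is then the bite over the charge. For delta that gives 11.0% against 11.3% read, a difference of 0.34 percentage points inside the scatter of 0.5 points, so in these two runs the bite did not follow the charge.

My reckoning builds up in steps. With the main step alone, solid turned straight into target, the bite is 58.1% of the charge on Tuesday's, 29.1% on Sunday's and 14.5% on Wednesday's, which is one molar value and a flat row. Adding a pool of dissolved material that waits for the enzyme lowers that value, and zeta's target, read at 14.2% of the charge, is 0.0185 M, less than the bite and 18.5% of Tuesday's charge. Solid is still present in Tuesday's by this reckoning, at 41.9%, so the three flasks should run alike. The last step is the free form. Enzyme at 10 µM can hold hardly any of that target, but the readings count free and bound together, so I commit to a flat row with 0.0185 M as my upper estimate of the free target, not as its value.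

The forecast differs from my reckoning in taking its number as the value: it gives 0.0187 M, 0.0187 M and 0.0187 M, shape hardly changes, holding that “solution stays on the same course in all three runs”.

The flask gives 0.00821 M, 0.00821 M and 0.00821 M; the row hardly changes.

    starting material + enzyme ⇌ complex (K = 32.0 /M, k = 1100 /M/s)
    solid substrate ⇌ starting material, rate k2*(cs2 - [starting material]) while solid is left; crystals form when [starting material] > cs2 (solubility = 40.0 mM, k = 6.80 × 10⁻⁴ /s)
    complex ⇌ enzyme + target (K = 0.440 M, k = 1.00 /s)
    starting material + target ⇌ idle adduct, settled at all times (K = 45.0 /M)

The bite told Tuesday's 41.9% of solid left, and 42.1% stands; on Wednesday's it told 85.5%, and 85.5% stands. Tuesday's target, free and bound counted, is 18.8% of the charge, and the free form is 8.21% of the charge, beside idle adduct at 21.1%, a percentage that counts each adduct twice. At 80.0 min in Tuesday's, complex has a half-life of 0.69 s by the forward rate of its step to enzyme and target alone, and starting material one of 2.0 min by the forward rate of its step to complex alone, so the first of these times is far shorter than the second. Complex is there in a steady state, made 1.00 times as fast as it is used up, each step taken net, and it holds 47.1% of the enzyme charged.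

All runs were computed from invented constants; noise was put on by code.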